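Everything rests on reading ring B as a ketone plus a C3 dialdehyde. Its hydroxyl-bearing carbon lies between the diaryl-ether carbon and the chain-bearing carbon. That carbon is taken as the carbonyl of a 21-membered aryloxymethyl ketone, and the two α-methylenes become its two neighbours. The remaining CH–C(NO2)–CH unit is nitromalonaldehyde. One double aldol condensation in dilute base forms both missing ring B bonds and aromatises. It leaves a nitro group para to the new phenol as the handle for the second hydroxyl. The precursor macrocycle carries ring A as its methyl ether and an O–CH2–C(=O)–(CH2)15 tether. It is assembled from a phenol and an α-chloroketone and closed by ring-closing metathesis.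

Key step: step 6

Remarks on the chemistry:
- **Stereochemistry:** the target has no stereocentre and no fixed double-bond geometry. The metathesis alkene is expected as an E/Z mixture and is saturated in the same step.
- **Carbon count:** 4 + 2 + 9 = 15 CH2 groups lie between ring A and the carbonyl of the macrocyclic ketone. One of them becomes the chain-bearing carbon of ring B, which leaves the 14 CH2 groups of the target.
- **Nitromalonaldehyde salt:** it is assumed to be a catalogue compound. It is heat- and impact-sensitive and is handled in small portions behind a shield.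

Step 1
Reactants: 1 3,5-dimethoxybenzyl bromide; 2 5-bromopent-1-ene
Product: 4 1-(hex-5-en-1-yl)-3,5-dimethoxybenzene, via pent-4-enylmagnesium bromide 3 (not isolated)
Conditions: 2, Mg, THF, 40 °C; then 1, Li2CuCl4 (3 mol %), THF, −10 °C → rt
Reagents that add atoms: magnesium, [Mg] (held only in 3, absent from 4)
Why: Copper-catalysed Kochi-type cross-coupling of a primary alkyl Grignard reagent with a benzylic bromide is a standard way to 5-alkylresorcinol dimethyl ethers, the pent-4-enyl reagent has no fast cyclisation path, and the terminal alkene and methyl ethers are spectators.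

Step 2
Reactants: 4 1-(hex-5-en-1-yl)-3,5-dimethoxybenzene
Product: 5 3-(hex-5-en-1-yl)-5-methoxyphenol
Conditions: NaSEt (3 equiv), DMF, 140 °C, N2; then 1 M HCl
Reagents that add atoms: none
Why: Nucleophilic aryl methyl ether cleavage (SN2 attack of thiolate on the O–CH3 carbon) should stop after one methyl group because the phenoxide charge makes the ring a much poorer leaving group for a second cleavage, which desymmetrises ring A, and thiolate is too weak a base to move the isolated alkene.

Step 3
Reactants: 6 11-bromoundec-1-ene; 7 2-chloro-N-methoxy-N-methylacetamide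
Product: 9 1-chlorotridec-12-en-2-one, via undec-10-enylmagnesium bromide 8 (not isolated)
Conditions: 6, Mg, THF, 40 °C; then 7, THF, −20 → 0 °C; 1 M HCl
Reagents that add atoms: magnesium, [Mg] (held only in 8, absent from 9)
Why: Weinreb ketone synthesis, in which the N-methoxy-N-methyl amide guarantees single addition and acyl attack at low temperature is much faster than displacement of chloride, is the usual way from this amide to chloromethyl ketones.

Step 4
Reactants: 5 3-(hex-5-en-1-yl)-5-methoxyphenol; 9 1-chlorotridec-12-en-2-one
Product: 10 1-[3-(hex-5-en-1-yl)-5-methoxyphenoxy]tridec-12-en-2-one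
Conditions: K2CO3, NaI (10 mol %), acetone, reflux
Reagents that add atoms: none
Why: Williamson ether synthesis on an α-halo ketone, a very fast SN2 electrophile further activated by catalytic Finkelstein exchange, needs only carbonate, and making the O–CH2 bond intermolecularly from a finished chloroketone means the free phenol never has to coexist with an activated acid or a diazoalkane.

Step 5
Reactants: 10 1-[3-(hex-5-en-1-yl)-5-methoxyphenoxy]tridec-12-en-2-one
Product: 12 1^5-methoxy-2-oxa-1(1,3)-benzenacyclononadecaphan-4-one, via macrocyclic alkene 11 (not isolated)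
Conditions: second-generation Grubbs catalyst RuCl2(=CHPh)(PCy3)(H2IMes) (5 mol %), CH2Cl2 (1 mM), reflux; evaporate; then H2 (1 atm), Pd/C, EtOAc, rt
Reagents that add atoms: none
Why: Ring-closing metathesis of two unhindered terminal alkenes at high dilution is driven by loss of ethene and is well established for unstrained rings of about twenty members, and the heterogeneous hydrogenation that follows saturates the E/Z alkene without touching the ketone or the aryl ethers.

Step 6
Reactants: 12 1^5-methoxy-2-oxa-1(1,3)-benzenacyclononadecaphan-4-one; 13 sodium nitromalonaldehyde monohydrate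
Product: 14 1^5-methoxy-3^5-nitro-2-oxa-1,3(1,3)-dibenzenacycloheptadecaphan-3^2-ol
Conditions: 13 (1.5 equiv), NaOH (1.5 equiv), EtOH–THF–H2O (one phase), N2, rt, 2–4 d; then 1 M HCl
Reagents that add atoms: none
Why: Hydroxide enolises 12, most easily at the OCH2 carbon that the aryloxy group acidifies, and aldol addition to one formyl group of 13 with loss of water makes the first new ring B bond; enolisation at the second α-methylene then closes ring B by a 6-(enolendo)-exo-trig aldol on the remaining formyl group, a mode that Baldwin's rules for enolates favour. A second dehydration and tautomerisation release the 4-nitrophenolate, so every reversible aldol equilibrium drains into an aromatic anion. The closest known reaction type is exactly this one, the condensation of ketones bearing two α-methylene groups, large-ring ketones included, with sodium nitromalonaldehyde to give 2,6-disubstituted or meta-bridged 4-nitrophenols. No stereocentre arises and no regiochemical choice exists, because the carbonyl carbon has only these two neighbours and either order of bond formation ends in the same arene, while the 18-atom bridge between the meta positions leaves the new ring unstrained. The selectivity needed is cross-condensation ahead of self-aldol and of autoxidation of the enolate, which the unhindered formyl groups, the excess of 13, the inert atmosphere and the irreversible aromatisation secure. The mixed solvent holds the lipophilic ketone and the salt in one phase, and the ring A methyl ether and the ether oxygen are inert to cold dilute base.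

Step 7
Reactants: 14 1^5-methoxy-3^5-nitro-2-oxa-1,3(1,3)-dibenzenacycloheptadecaphan-3^2-ol
Product: 15 3^5-amino-1^5-methoxy-2-oxa-1,3(1,3)-dibenzenacycloheptadecaphan-3^2-ol
Conditions: H2 (1 atm), Pd/C, EtOAc–EtOH, rt; filter under N2, use at once
Reagents that add atoms: none
Why: Catalytic hydrogenation of an aromatic nitro group to the amine is fast at one atmosphere, and the molecule holds no benzylic C–O bond, halide or alkene that could be lost.

Step 8
Reactants: 15 3^5-amino-1^5-methoxy-2-oxa-1,3(1,3)-dibenzenacycloheptadecaphan-3^2-ol
Product: 17 1^5-methoxy-2-oxa-1,3(1,3)-dibenzenacycloheptadecaphane-3^2,3^5-diol, via macrocyclic quinone 16 (not isolated)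
Conditions: 15 in THF–1 M HCl added to FeCl3 (4 equiv), 1 M HCl, 0 °C; extract (Et2O); then shake with aq Na2S2O4
Reagents that add atoms: water, O
Why: Two-electron oxidation of a p-aminophenol by FeCl3 in aqueous acid with hydrolytic loss of nitrogen as ammonium is the classical route to p-benzoquinones, inverse addition into acid keeps unoxidised amine protonated and away from the aryloxyquinone, the ring A aryl ether is far harder to oxidise, and dithionite then reduces the quinone to the hydroquinone in the extract.

Step 9
Reactants: 17 1^5-methoxy-2-oxa-1,3(1,3)-dibenzenacycloheptadecaphane-3^2,3^5-diol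
Product: 18 2-oxa-1,3(1,3)-dibenzenacycloheptadecaphane-1^5,3^2,3^5-triol (CNP0393720.0)
Conditions: BBr3 (5 equiv), CH2Cl2, −78 °C → rt; then H2O (degassed), Ar
Reagents that add atoms: none
Why: BBr3 cleavage of an aryl methyl ether runs by O-coordination and bromide attack on the methyl carbon, a path closed to the diaryl ether because it has no sp3 C–O carbon, and the excess reagent only masks the free hydroxyl groups until the aqueous work-up.

Compound list (locant 1^n is position n of ring A and 3^n is position n of ring B)
1 | 3,5-dimethoxybenzyl bromide | COc1cc(CBr)cc(OC)c1 | starting material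
2 | 5-bromopent-1-ene | C=CCCCBr | starting material
3 | pent-4-enylmagnesium bromide | C=CCCC[Mg]Br | intermediate
4 | 1-(hex-5-en-1-yl)-3,5-dimethoxybenzene | COc1cc(CCCCC=C)cc(OC)c1 | intermediate
5 | 3-(hex-5-en-1-yl)-5-methoxyphenol | COc1cc(O)cc(CCCCC=C)c1 | intermediate
6 | 11-bromoundec-1-ene | C=CCCCCCCCCCBr | starting material
7 | 2-chloro-N-methoxy-N-methylacetamide | CON(C)C(=O)CCl | starting material
8 | undec-10-enylmagnesium bromide | C=CCCCCCCCCC[Mg]Br | intermediate
9 | 1-chlorotridec-12-en-2-one | ClCC(=O)CCCCCCCCCC=C | intermediate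
10 | 1-[3-(hex-5-en-1-yl)-5-methoxyphenoxy]tridec-12-en-2-one | COc1cc(CCCCC=C)cc(OCC(=O)CCCCCCCCCC=C)c1 | intermediate
11 | 1^5-methoxy-2-oxa-1(1,3)-benzenacyclononadecaphan-14-en-4-one (E/Z mixture, geometry not defined) | COc1cc2cc(c1)OCC(=O)CCCCCCCCCC=CCCCC2 | intermediate
12 | 1^5-methoxy-2-oxa-1(1,3)-benzenacyclononadecaphan-4-one (21-membered ring: ring A C1–O–CH2–C(=O)–(CH2)15–ring A C3, OMe on ring A C5) | COc1cc2cc(c1)OCC(=O)CCCCCCCCCCCCCCC2 | intermediate
13 | sodium nitromalonaldehyde monohydrate | [Na+].[O-]C=C(C=O)[N+](=O)[O-].O | starting material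
14 | 1^5-methoxy-3^5-nitro-2-oxa-1,3(1,3)-dibenzenacycloheptadecaphan-3^2-ol (ring B: OH between ether carbon and chain carbon, NO2 para to OH) | COc1cc2cc(c1)Oc1cc([N+](=O)[O-])cc(c1O)CCCCCCCCCCCCCC2 | intermediate
15 | 3^5-amino-1^5-methoxy-2-oxa-1,3(1,3)-dibenzenacycloheptadecaphan-3^2-ol | COc1cc2cc(c1)Oc1cc(N)cc(c1O)CCCCCCCCCCCCCC2 | intermediate
16 | macrocyclic 2-aryloxy-6-alkyl-1,4-benzoquinone (ring B oxidised, ring A still OMe) | COc1cc2cc(c1)OC1=CC(=O)C=C(C1=O)CCCCCCCCCCCCCC2 | intermediate
17 | 1^5-methoxy-2-oxa-1,3(1,3)-dibenzenacycloheptadecaphane-3^2,3^5-diol | COc1cc2cc(c1)Oc1cc(O)cc(c1O)CCCCCCCCCCCCCC2 | intermediate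
18 | 2-oxa-1,3(1,3)-dibenzenacycloheptadecaphane-1^5,3^2,3^5-triol (CNP0393720.0) | Oc1cc2cc(c1)Oc1cc(O)cc(c1O)CCCCCCCCCCCCCC2 | target

Total step count: 9
Longest linear sequence: 8 (steps 1, 2, 4, 5, 6, 7, 8, 9)

Steps most likely to fail

Step 6. Hydroxide may degrade the dialdehyde salt by deformylation. The enolate may be lost to self-aldol or autoxidation before both aldol events and the aromatisation are complete, or the sequence may stall after the first condensation. The fallback gives up arene construction and buys ring B. It sets out from 5 and comes back at 18.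
- Purchased 2,6-dibromo-4-methoxyphenol is O-methylated (MeI, K2CO3, acetone) to 1,3-dibromo-2,5-dimethoxybenzene F1.
- A threefold excess of F1 is joined to 5 by Ullmann diaryl ether coupling (CuI, picolinic acid, K3PO4, DMSO, 90 °C). This gives 1-bromo-3-[3-(hex-5-en-1-yl)-5-methoxyphenoxy]-2,5-dimethoxybenzene F2.
- Purchased 10-bromodec-1-ene with Zn and LiCl in THF gives dec-9-en-1-ylzinc bromide F3.
- Negishi coupling of F3 with F2 (Pd(OAc)2, SPhos, THF) gives 1-(dec-9-en-1-yl)-3-[3-(hex-5-en-1-yl)-5-methoxyphenoxy]-2,5-dimethoxybenzene F4.
- Ring-closing metathesis under the conditions of step 5 gives the macrocyclic alkene trimethyl ether F5, and hydrogenation over Pd/C gives the saturated trimethyl ether F6.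
- BBr3 in CH2Cl2 frees all three phenols to give 18.

Step 5. Intermolecular metathesis (oligomerisation) may compete with closure of the conformationally unbiased 21-membered ring. The fallback moves the ring-closing event from the C=C bond to the O–CH2 bond. It sets out from 5 and 9 and comes back at 11.
- Cross-metathesis of 5 with a fourfold excess of 9 uses second-generation Hoveyda–Grubbs catalyst RuCl2(=CH-C6H4-2-OiPr)(H2IMes) in CH2Cl2 at reflux. It should give 1-chloro-17-(3-hydroxy-5-methoxyphenyl)heptadec-12-en-2-one F7 as an E/Z mixture.
- Slow addition of F7 to Cs2CO3 in MeCN at 60 °C (final about 1 mM) closes the ring by irreversible intramolecular Williamson alkylation of the cesium phenoxide. This gives 11, which is hydrogenated as in step 5.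

Step 8. Amine that is still unoxidised may add to the newly formed quinone, or displace its aryloxy group and so open the macrocycle. Hydrolysis of the C=N stage may also be slow for so lipophilic a substrate. The fallback avoids the quinone level altogether. It sets out from 14 and comes back at 18.
- The acidic phenol of 14 is methylated (MeI, K2CO3, DMF) to the nitro dimethyl ether F8.
- Hydrogenation (H2, Pd/C) gives the aniline F9.
- Diazotisation (tBuONO, BF3·OEt2, THF, −15 °C) gives the arenediazonium tetrafluoroborate F10.
- Copper-mediated hydroxydediazoniation (Cu2O, Cu(NO3)2, H2O, rt) gives the monophenol dimethyl ether F11.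
- BBr3 cleaves both methyl ethers to give 18.

Further compounds
F1 | step 6 | 1,3-dibromo-2,5-dimethoxybenzene | COc1cc(Br)c(OC)c(Br)c1
F2 | step 6 | 1-bromo-3-[3-(hex-5-en-1-yl)-5-methoxyphenoxy]-2,5-dimethoxybenzene | COc1cc(Br)c(OC)c(Oc2cc(OC)cc(CCCCC=C)c2)c1
F3 | step 6 | dec-9-en-1-ylzinc bromide | C=CCCCCCCCC[Zn]Br
F4 | step 6 | 1-(dec-9-en-1-yl)-3-[3-(hex-5-en-1-yl)-5-methoxyphenoxy]-2,5-dimethoxybenzene | COc1cc(CCCCCCCCC=C)c(OC)c(Oc2cc(OC)cc(CCCCC=C)c2)c1
F5 | step 6 | 1^5,3^2,3^5-trimethoxy-2-oxa-1,3(1,3)-dibenzenacycloheptadecaphan-12-ene (E/Z mixture) | COc1cc2cc(c1)Oc1cc(OC)cc(c1OC)CCCCCCCCC=CCCCC2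
F6 | step 6 | 1^5,3^2,3^5-trimethoxy-2-oxa-1,3(1,3)-dibenzenacycloheptadecaphane | COc1cc2cc(c1)Oc1cc(OC)cc(c1OC)CCCCCCCCCCCCCC2
F7 | step 5 | 1-chloro-17-(3-hydroxy-5-methoxyphenyl)heptadec-12-en-2-one (E/Z mixture) | COc1cc(O)cc(CCCCC=CCCCCCCCCCC(=O)CCl)c1
F8 | step 8 | 1^5,3^2-dimethoxy-3^5-nitro-2-oxa-1,3(1,3)-dibenzenacycloheptadecaphane | COc1cc2cc(c1)Oc1cc([N+](=O)[O-])cc(c1OC)CCCCCCCCCCCCCC2
F9 | step 8 | 1^5,3^2-dimethoxy-2-oxa-1,3(1,3)-dibenzenacycloheptadecaphan-3^5-amine | COc1cc2cc(c1)Oc1cc(N)cc(c1OC)CCCCCCCCCCCCCC2
F10 | step 8 | 1^5,3^2-dimethoxy-2-oxa-1,3(1,3)-dibenzenacycloheptadecaphane-3^5-diazonium tetrafluoroborate | COc1cc2cc(c1)Oc1cc([N+]#N)cc(c1OC)CCCCCCCCCCCCCC2.F[B-](F)(F)F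
F11 | step 8 | 1^5,3^2-dimethoxy-2-oxa-1,3(1,3)-dibenzenacycloheptadecaphan-3^5-ol | COc1cc2cc(c1)Oc1cc(O)cc(c1OC)CCCCCCCCCCCCCC2
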